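**Remark on the chemistry.** The target SMILES places H5, the C20 methyl, the C19 carboxyl and the C9 side chain on one face (4S,5S,9S,10R,13R), which is a cis A/B fusion; the route is built for exactly this isomer. Labdane locants are used for all intermediates. C4 in 11/12, C8 in 28/29 and C7 in 31/32 form as epimer mixtures that converge, so they are drawn without a descriptor; 22 is an E/Z mixture.

## Retrosynthetic overview

1. Target 36 ⇒ hydroxy acid 34 (late C13 acetylation); the C8=C17 methylene comes from α-methylenation of a C7 ketone followed by allylic-formate hydrogenolysis; C9–C11 comes from conjugate addition of the (R)-linalool-derived C11–C16 Grignard reagent to ring-B enone 18.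
2. 18 ⇒ ring-A cyclohexene acid 15 ⇒ vinyl δ-lactone 12 by a lactone-enolate Claisen ring contraction (C3–C4 formed, C1–O broken). The feature used: C4 is quaternary, carries the C18 methyl and the C19 carboxyl, and is bonded to the ring-A methylene C3, with C19 syn to C20 across the cis ring fusion.
3. 12 ⇒ dienone propanoate 10 by a desymmetrising intramolecular Michael addition (C4–C5) and a conjugate reduction stored as the C7 silyl enol ether.
4. 10 ⇒ benzoic acid by Birch reductive methylation, vinyl addition and kinetic resolution; the C1 carbinol is the only source of ring chirality and is consumed in the key step.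
5. Ring order: ring B (the benzoic acid ring) → sacrificial δ-lactone → ring A.

Key step: step 10

## Route

Step 1
Reactants: 1 benzoic acid
Product: 2 1-methylcyclohexa-2,5-diene-1-carboxylic acid
Conditions: Li, NH3(l)/THF, −78 °C; MeI; aq. HCl
Reagents that add atoms: iodomethane, CI
Why: Birch reduction of the benzoate gives the ring-protonated carboxylate enediolate, which is C-methylated at the ipso carbon (Birch reductive alkylation) to give the 1,4-diene with the future C10 quaternary carbon, still achiral.

Step 2
Reactants: 2 1-methylcyclohexa-2,5-diene-1-carboxylic acid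
Product: 3 (1-methylcyclohexa-2,5-dien-1-yl)methanol
Conditions: LiAlH4, THF, 0 °C → reflux; Fieser work-up
Reagents that add atoms: none
Why: Hydride reduction of the acid to the neopentyl alcohol leaves the isolated ring alkenes untouched.

Step 3
Reactants: 3 (1-methylcyclohexa-2,5-dien-1-yl)methanol
Product: 4 1-methylcyclohexa-2,5-diene-1-carbaldehyde
Conditions: Dess–Martin periodinane, NaHCO3, CH2Cl2, 0 °C → rt; used crude
Reagents that add atoms: none
Why: Buffered Dess–Martin oxidation gives the non-enolisable aldehyde under neutral conditions, which avoids acid-induced aromatisation of the dihydroarene.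

Step 4
Reactants: 4 1-methylcyclohexa-2,5-diene-1-carbaldehyde; 5 vinylmagnesium bromide
Product: 6 rac-1-(1-methylcyclohexa-2,5-dien-1-yl)prop-2-en-1-ol
Conditions: THF, −78 → 0 °C; aq. NH4Cl
Reagents that add atoms: none
Why: Grignard 1,2-addition to a non-enolisable aldehyde creates the C1 carbinol as a racemate, resolved in step 5.

Step 5
Reactants: 6 rac-1-(1-methylcyclohexa-2,5-dien-1-yl)prop-2-en-1-ol
Product: 7 (R)-1-(1-methylcyclohexa-2,5-dien-1-yl)prop-2-en-1-ol
Conditions: Ti(OiPr)4, D-(−)-diisopropyl tartrate, t-BuOOH (0.6 equiv), 4 Å MS, CH2Cl2, −20 °C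
Reagents that add atoms: none
Why: Sharpless kinetic resolution of a secondary allylic alcohol: with the D-tartrate the (S)-enantiomer is epoxidised fast (the carbinol substituent lies away from the face of oxygen delivery), so (R)-7 should be recovered in high enantiomeric purity just past half conversion, the α-quaternary group enlarging the rate difference and the homoallylic ring alkenes being inert.

Step 6
Reactants: 7 (R)-1-(1-methylcyclohexa-2,5-dien-1-yl)prop-2-en-1-ol; 8 propanoyl chloride
Product: 9 (R)-1-(1-methylcyclohexa-2,5-dien-1-yl)allyl propanoate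
Conditions: pyridine, DMAP (cat.), CH2Cl2, 0 °C → rt
Reagents that add atoms: none
Why: DMAP-catalysed O-acylation installs C19, C4 and C18 without touching C1.

Step 7
Reactants: 9 (R)-1-(1-methylcyclohexa-2,5-dien-1-yl)allyl propanoate
Product: 10 (R)-1-(1-methyl-4-oxocyclohexa-2,5-dien-1-yl)allyl propanoate
Conditions: Rh2(cap)4 (dirhodium tetracaprolactamate, 1 mol %), t-BuOOH (5 equiv), K2CO3, CH2Cl2, rt
Reagents that add atoms: tert-butyl hydroperoxide, CC(C)(C)OO
Why: Peroxyl-radical allylic oxidation attacks the doubly allylic C7 methylene far faster than any other C–H, and the dienyl termini are shielded by the quaternary carbon, so the cross-conjugated 4,4-disubstituted dienone with two diastereotopic enone arms should result.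

Step 8
Reactants: 10 (R)-1-(1-methyl-4-oxocyclohexa-2,5-dien-1-yl)allyl propanoate
Product: 11 vinyl δ-lactone enone (1R 5R 10R)
Conditions: LiN(SiMe3)2 (1.05 equiv), THF, −78 °C; AcOH quench at −78 °C
Reagents that add atoms: none
Why: Intramolecular Michael addition (6-enolendo-exo-trig) of the propanoate lithium enolate forms C4–C5, the short tether forcing a cis-fused δ-lactone, and a chair transition state with the C1 vinyl group equatorial selects the enone arm that leaves the vinyl cis to C9, so C1 sets C5 and C10, while at −78 °C the lithium enolate is too cold to undergo its own acyclic [3,3] shift.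

Step 9
Reactants: 11 vinyl δ-lactone enone (1R 5R 10R)
Product: 12 vinyl δ-lactone C7 tert-butyldimethylsilyl enol ether (1R 5R 10R)
Conditions: [(Ph3P)CuH]6 (0.35 equiv), t-BuMe2SiCl (2.5 equiv), benzene/THF, rt; filtration through Et3N-deactivated silica
Reagents that add atoms: tert-butyldimethylsilyl chloride, CC(C)(C)[Si](C)(C)Cl
Why: Copper hydride conjugate reduction with silyl trapping delivers hydride to C9 and O-silylates the copper enolate, giving only the C7=C8 enol ether while the vinyl group and lactone are inert to this hydride; the enol ether masks the ketone from the amide base of step 10 and records where the C8=C9 enone must return in step 13.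

Step 10
Reactants: 12 vinyl δ-lactone C7 tert-butyldimethylsilyl enol ether (1R 5R 10R)
Product: 15 ring-A cyclohexene C19 acid, via silyl ketene acetal 13 (not isolated), via trimethylsilyl ester 14 (not isolated)
Conditions: LiN(iPr)2 (1.3 equiv), Me3SiCl/Et3N (3 equiv, present from the start), THF, −78 °C → rt; solvent exchange, toluene, 105 °C; H2O, pH 5 buffer
Reagents that add atoms: chlorotrimethylsilane, C[Si](C)(C)Cl (silyl groups of 13 and 14 only; none of its atoms remain in 15)
Why: LiN(iPr)2 removes the C4 proton of the lactone and in situ O-silylation gives the cyclic ketene acetal 13, in which C4=C19–O–C1–C2=C3 is a 1,5-diene; on heating a concerted suprafacial [3,3] shift forms C3–C4 as C1–O breaks and gives silyl ester 14, hydrolysed on work-up. The closest known reaction is the Ireland–Claisen rearrangement in its ring-contracting form, in which silyl ketene acetals of vinyl-substituted lactones give cycloalkene carboxylic acids. Ring A (C1, C2, C3, C4, C5, C10) closes pericyclically through a six-membered boat transition state that, together with the C5–C10 bond, has the shape of bicyclo[2.2.2]octane, so a six-membered carbocycle with a cis C1=C2 bond replaces the six-membered lactone and the cis C5–C10 fusion is untouched. C4 is the only new stereocentre and is dictated by C1: because the vinyl group is cis to C9, the C2–C3 bridge must form on the face of C6 and C9, and the carboxyl, the remnant of the O–C19 bridge, stays on the face of H5 and the C20 methyl whichever C4 epimer of 12 enters. The step needs the [3,3] path to outrun C-silylation and hydrolysis of the ketene acetal and needs ring B to stay inert; in situ silylation at −78 °C, strictly aprotic heating and the C7 silyl enol ether, which has no acidic proton and is stable to the amide base, secure this.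

Step 11
Reactants: 15 ring-A cyclohexene C19 acid
Product: 16 2-(trimethylsilyl)ethyl ester of 15
Conditions: Me3SiCH2CH2OH, PPh3, DIAD, THF, 0 °C → rt
Reagents that add atoms: 2-(trimethylsilyl)ethanol, C[Si](C)(C)CCO
Why: In the Mitsunobu esterification the hindered tertiary carboxylate acts as nucleophile toward the primary alkoxyphosphonium ion, so the crowded C19 carbonyl is never attacked, and the resulting ester is later removable with fluoride.

Step 12
Reactants: 16 2-(trimethylsilyl)ethyl ester of 15
Product: 17 ring-A saturated ester (C7=C8 silyl enol ether kept)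
Conditions: H2 (3 atm), RhCl(PPh3)3 (10 mol %), benzene, rt
Reagents that add atoms: none
Why: Homogeneous hydrogenation with RhCl(PPh3)3 reduces the cis-disubstituted C1=C2 alkene and should spare the trisubstituted, electron-rich silyl enol ether; no stereocentre is formed.

Step 13
Reactants: 17 ring-A saturated ester (C7=C8 silyl enol ether kept)
Product: 18 ring-B enone (C7=O C8=C9)
Conditions: Pd(OAc)2 (1.2 equiv), MeCN, 40 °C
Reagents that add atoms: none
Why: Saegusa–Ito oxidation: the palladium enolate forms at C8 and β-hydride elimination can only take a C9 hydrogen, so the enone returns regiospecifically on the C8–C9 side.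

Step 14
Reactants: 19 (R)-linalool
Product: 20 (R)-linalool tert-butyldimethylsilyl ether
Conditions: t-BuMe2SiOTf, 2,6-lutidine, CH2Cl2, 0 °C → rt
Reagents that add atoms: tert-butyldimethylsilyl triflate, CC(C)(C)[Si](C)(C)OS(=O)(=O)C(F)(F)F
Why: The silyl triflate silylates the tertiary allylic alcohol under non-acidic conditions, so the future C13 centre keeps its configuration.

Step 15
Reactants: 20 (R)-linalool tert-butyldimethylsilyl ether
Product: 21 (R)-4-[(tert-butyldimethylsilyl)oxy]-4-methylhex-5-enal
Conditions: O3, CH2Cl2/MeOH, −78 °C, Sudan Red 7B end point; Me2S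
Reagents that add atoms: ozone, [O-][O+]=O
Why: Ozone attacks the electron-rich trisubstituted alkene much faster than the vinyl group, which is hindered and inductively deactivated by the neighbouring silyloxy-bearing quaternary carbon, and the dye marks the end point.

Step 16
Reactants: 21 (R)-4-[(tert-butyldimethylsilyl)oxy]-4-methylhex-5-enal
Product: 22 (R)-1,4-bis[(tert-butyldimethylsilyl)oxy]-4-methylhexa-1,5-diene
Conditions: t-BuMe2SiOTf, Et3N, CH2Cl2, 0 °C → rt
Reagents that add atoms: tert-butyldimethylsilyl triflate, CC(C)(C)[Si](C)(C)OS(=O)(=O)C(F)(F)F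
Why: Soft enolisation converts the aldehyde into its silyl enol ether, marking the C–C bond that must be cut to remove the surplus carbon.

Step 17
Reactants: 22 (R)-1,4-bis[(tert-butyldimethylsilyl)oxy]-4-methylhexa-1,5-diene
Product: 24 (R)-3-[(tert-butyldimethylsilyl)oxy]-3-methylpent-4-en-1-ol, via nor-aldehyde 23 (not isolated)
Conditions: O3, CH2Cl2/MeOH, −78 °C, Sudan Red 7B end point; NaBH4, −78 → 0 °C
Reagents that add atoms: ozone, [O-][O+]=O
Why: The enol ether is far more electron-rich than the vinyl group and is cleaved selectively, excising one carbon as silyl formate, and immediate borohydride reduction of the β-silyloxy aldehyde prevents its β-elimination.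

Step 18
Reactants: 24 (R)-3-[(tert-butyldimethylsilyl)oxy]-3-methylpent-4-en-1-ol
Product: 25 (R)-5-bromo-3-methyl-3-[(tert-butyldimethylsilyl)oxy]pent-1-ene
Conditions: CBr4, PPh3, imidazole, CH2Cl2, 0 °C
Reagents that add atoms: carbon tetrabromide, BrC(Br)(Br)Br
Why: Appel bromination of the primary alcohol proceeds by SN2 displacement under neutral conditions that the tertiary allylic silyl ether tolerates.

Step 19
Reactants: 25 (R)-5-bromo-3-methyl-3-[(tert-butyldimethylsilyl)oxy]pent-1-ene; 18 ring-B enone (C7=O C8=C9)
Product: 27 C9-alkylated C7 trimethylsilyl enol ether, via Grignard reagent 26 (not isolated)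
Conditions: 25, Mg, THF, rt; then CuBr·SMe2 (10 mol %), HMPA, Me3SiCl, 18, THF, −78 → −40 °C; Et3N, pentane, filtration
Reagents that add atoms: magnesium, [Mg] (in 26 only); chlorotrimethylsilane, C[Si](C)(C)Cl
Why: Copper-catalysed, chlorosilane-accelerated conjugate addition of the Grignard reagent forms C9–C11 and traps the enolate as the C7=C8 silyl enol ether; C9 is set by axial attack anti to the pseudoaxial C10–C1 bond on the convex face that carries H5 and the C20 methyl, the opposite face being blocked by ring A and its C4 quaternary carbon, while C13 comes unchanged from linalool.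

Step 20
Reactants: 27 C9-alkylated C7 trimethylsilyl enol ether
Product: 30 α-methylene ketone (C7=O C8=C17), via Mannich base 28 (not isolated), via trimethylammonium iodide 29 (not isolated)
Conditions: CH2=NMe2+ I−, CH2Cl2, rt; aq. NaHCO3; MeI, Et2O; DBU, CH2Cl2, rt
Reagents that add atoms: N,N-dimethylmethyleneiminium iodide, C=[N+](C)C.[I-]; iodomethane, CI (in 29 only)
Why: The silyl enol ether reacts regiospecifically at C8 with the iminium salt (Mannich reaction), and quaternisation followed by E1cB loss of trimethylamine gives the exocyclic enone, erasing the transient C8 centre; C9–H is not activated by the carbonyl, so the exocyclic position should hold.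

Step 21
Reactants: 30 α-methylene ketone (C7=O C8=C17)
Product: 31 C7 allylic alcohol
Conditions: NaBH4, CeCl3·7H2O, MeOH, −78 → 0 °C
Reagents that add atoms: none
Why: Luche conditions enforce 1,2-reduction of the α-methylene ketone, and the C7 configuration is irrelevant because C7 becomes a methylene in step 23.

Step 22
Reactants: 31 C7 allylic alcohol
Product: 32 C7 allylic formate
Conditions: HCO2H, DCC, DMAP (cat.), CH2Cl2, 0 °C → rt
Reagents that add atoms: formic acid, OC=O
Why: Carbodiimide-mediated formylation installs the leaving group that also serves as the internal hydride source for step 23.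

Step 23
Reactants: 32 C7 allylic formate
Product: 33 labda-8(17),14-diene with C13 silyl ether and C19 2-(trimethylsilyl)ethyl ester
Conditions: Pd(OAc)2 (5 mol %), n-Bu3P (20 mol %), 1,4-dioxane, 80 °C
Reagents that add atoms: none
Why: Zerovalent palladium (formed in situ) ionises the allylic formate to the C7–C8–C17 π-allyl complex, and decarboxylative hydride transfer goes to the more substituted terminus C7 (palladium-catalysed allylic formate hydrogenolysis), which removes the C7 oxygen and keeps the less substituted exocyclic C8=C17 alkene; the C13 silyl ether is not ionised.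

Step 24
Reactants: 33 labda-8(17),14-diene with C13 silyl ether and C19 2-(trimethylsilyl)ethyl ester
Product: 34 13-hydroxy-19-oic acid
Conditions: Bu4NF (6 equiv), THF, 50 °C; aq. NH4Cl, pH 4
Reagents that add atoms: none
Why: Fluoride attacks silicon only, fragmenting the 2-silylethyl ester to ethylene and the carboxylate and cleaving the tertiary silyl ether, so the hindered C19 carbonyl and both alkenes are not touched.

Step 25
Reactants: 34 13-hydroxy-19-oic acid
Product: 36 target (4S,5S,9S,10R,13R)-13-acetoxylabda-8(17),14-dien-19-oic acid, via mixed anhydride 35 (not isolated)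
Conditions: Ac2O (5 equiv), DMAP (0.3 equiv), Et3N, CH2Cl2, rt; then THF/aq. NaHCO3, rt; acidify to pH 4
Reagents that add atoms: acetic anhydride, CC(=O)OC(C)=O
Why: DMAP-catalysed acetylation esterifies the tertiary allylic alcohol with retention at C13, and the mixed acetic anhydride formed at the hindered acid is hydrolysed at its unhindered acetyl carbonyl during the bicarbonate work-up, returning the free C19 acid.

## Compound list

1 | benzoic acid | OC(=O)c1ccccc1 | starting material
2 | 1-methylcyclohexa-2,5-diene-1-carboxylic acid | CC1(C(=O)O)C=CCC=C1 | intermediate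
3 | (1-methylcyclohexa-2,5-dien-1-yl)methanol | CC1(CO)C=CCC=C1 | intermediate
4 | 1-methylcyclohexa-2,5-diene-1-carbaldehyde | CC1(C=O)C=CCC=C1 | intermediate
5 | vinylmagnesium bromide | C=C[Mg]Br | starting material
6 | rac-1-(1-methylcyclohexa-2,5-dien-1-yl)prop-2-en-1-ol | C=CC(O)C1(C)C=CCC=C1 | intermediate
7 | (R)-1-(1-methylcyclohexa-2,5-dien-1-yl)prop-2-en-1-ol | C=C[C@@H](O)C1(C)C=CCC=C1 | intermediate
8 | propanoyl chloride | CCC(=O)Cl | starting material
9 | (R)-1-(1-methylcyclohexa-2,5-dien-1-yl)allyl propanoate | C=C[C@@H](OC(=O)CC)C1(C)C=CCC=C1 | intermediate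
10 | (R)-1-(1-methyl-4-oxocyclohexa-2,5-dien-1-yl)allyl propanoate | C=C[C@@H](OC(=O)CC)C1(C)C=CC(=O)C=C1 | intermediate
11 | vinyl δ-lactone enone: lactone C1–O–C19(=O)–C4(CH3)–C5–C10(CH3) cis-fused to ring B (C7=O, C8=C9), vinyl on C1 cis to C9; 1R,5R,10R, C4 epimers | C=C[C@H]1OC(=O)C(C)[C@H]2CC(=O)C=C[C@@]12C | intermediate
12 | vinyl δ-lactone with C7 tert-butyldimethylsilyl enol ether (C7=C8); 1R,5R,10R, C4 epimers (key-step precursor) | C=C[C@H]1OC(=O)C(C)[C@H]2CC(O[Si](C)(C)C(C)(C)C)=CC[C@@]12C | intermediate
13 | trimethylsilyl ketene acetal of 12 (C4=C19) | C=C[C@H]1OC(O[Si](C)(C)C)=C(C)[C@H]2CC(O[Si](C)(C)C(C)(C)C)=CC[C@@]12C | intermediate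
14 | trimethylsilyl ester of 15 | C1C=C(O[Si](C)(C)C(C)(C)C)C[C@H]2[C@]1(C)C=CC[C@]2(C)C(=O)O[Si](C)(C)C | intermediate
15 | ring-A cyclohexene C19 acid: cis-decalin, C1=C2, C4 with CH3 and CO2H, C7=C8 silyl enol ether; CO2H, C20 and H5 on one face (key-step product) | C1C=C(O[Si](C)(C)C(C)(C)C)C[C@H]2[C@]1(C)C=CC[C@]2(C)C(=O)O | intermediate
16 | 2-(trimethylsilyl)ethyl ester of 15 | C1C=C(O[Si](C)(C)C(C)(C)C)C[C@H]2[C@]1(C)C=CC[C@]2(C)C(=O)OCC[Si](C)(C)C | intermediate
17 | 1,2-dihydro derivative of 16 (ring A saturated, C7=C8 silyl enol ether) | C1C=C(O[Si](C)(C)C(C)(C)C)C[C@H]2[C@]1(C)CCC[C@]2(C)C(=O)OCC[Si](C)(C)C | intermediate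
18 | ring-B enone: cis-decalin 2-(trimethylsilyl)ethyl C19 ester with C7=O and C8=C9 | C1=CC(=O)C[C@H]2[C@]1(C)CCC[C@]2(C)C(=O)OCC[Si](C)(C)C | intermediate
19 | (R)-linalool | CC(C)=CCC[C@](C)(C=C)O | starting material
20 | (R)-linalool tert-butyldimethylsilyl ether | CC(C)=CCC[C@](C)(C=C)O[Si](C)(C)C(C)(C)C | intermediate
21 | (R)-4-[(tert-butyldimethylsilyl)oxy]-4-methylhex-5-enal | O=CCC[C@](C)(C=C)O[Si](C)(C)C(C)(C)C | intermediate
22 | (R)-1,4-bis[(tert-butyldimethylsilyl)oxy]-4-methylhexa-1,5-diene (E/Z) | CC(C)(C)[Si](C)(C)OC=CC[C@](C)(C=C)O[Si](C)(C)C(C)(C)C | intermediate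
23 | (R)-3-[(tert-butyldimethylsilyl)oxy]-3-methylpent-4-enal | O=CC[C@](C)(C=C)O[Si](C)(C)C(C)(C)C | intermediate
24 | (R)-3-[(tert-butyldimethylsilyl)oxy]-3-methylpent-4-en-1-ol | OCC[C@](C)(C=C)O[Si](C)(C)C(C)(C)C | intermediate
25 | (R)-5-bromo-3-methyl-3-[(tert-butyldimethylsilyl)oxy]pent-1-ene | BrCC[C@](C)(C=C)O[Si](C)(C)C(C)(C)C | intermediate
26 | Grignard reagent of 25 | Br[Mg]CC[C@](C)(C=C)O[Si](C)(C)C(C)(C)C | intermediate
27 | C9-alkylated C7 trimethylsilyl enol ether (C7=C8; side chain on C9 cis to C20) | C=C[C@@](C)(CC[C@H]1C=C(O[Si](C)(C)C)C[C@H]2[C@]1(C)CCC[C@]2(C)C(=O)OCC[Si](C)(C)C)O[Si](C)(C)C(C)(C)C | intermediate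
28 | C8 (dimethylamino)methyl C7 ketone (Mannich base) | C=C[C@@](C)(CC[C@H]1C(CN(C)C)C(=O)C[C@H]2[C@]1(C)CCC[C@]2(C)C(=O)OCC[Si](C)(C)C)O[Si](C)(C)C(C)(C)C | intermediate
29 | trimethylammonium iodide of 28 | C=C[C@@](C)(CC[C@H]1C(C[N+](C)(C)C)C(=O)C[C@H]2[C@]1(C)CCC[C@]2(C)C(=O)OCC[Si](C)(C)C)O[Si](C)(C)C(C)(C)C.[I-] | intermediate
30 | α-methylene ketone (C7=O, C8=C17) | C=C[C@@](C)(CC[C@H]1C(=C)C(=O)C[C@H]2[C@]1(C)CCC[C@]2(C)C(=O)OCC[Si](C)(C)C)O[Si](C)(C)C(C)(C)C | intermediate
31 | C7 allylic alcohol (C8=C17) | C=C[C@@](C)(CC[C@H]1C(=C)C(O)C[C@H]2[C@]1(C)CCC[C@]2(C)C(=O)OCC[Si](C)(C)C)O[Si](C)(C)C(C)(C)C | intermediate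
32 | C7 allylic formate | C=C[C@@](C)(CC[C@H]1C(=C)C(OC=O)C[C@H]2[C@]1(C)CCC[C@]2(C)C(=O)OCC[Si](C)(C)C)O[Si](C)(C)C(C)(C)C | intermediate
33 | 2-(trimethylsilyl)ethyl 13-[(tert-butyldimethylsilyl)oxy]labda-8(17),14-dien-19-oate (cis A/B) | C=C[C@@](C)(CC[C@H]1C(=C)CC[C@H]2[C@]1(C)CCC[C@]2(C)C(=O)OCC[Si](C)(C)C)O[Si](C)(C)C(C)(C)C | intermediate
34 | 13-hydroxylabda-8(17),14-dien-19-oic acid (cis A/B) | C=C[C@@](C)(CC[C@H]1C(=C)CC[C@H]2[C@]1(C)CCC[C@]2(C)C(=O)O)O | intermediate
35 | mixed acetic anhydride of 36 | C=C[C@@](C)(CC[C@H]1C(=C)CC[C@H]2[C@]1(C)CCC[C@]2(C)C(=O)OC(C)=O)OC(C)=O | intermediate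
36 | (4S,5S,9S,10R,13R)-13-acetoxylabda-8(17),14-dien-19-oic acid | C=C[C@@](C)(CC[C@H]1C(=C)CC[C@H]2[C@]1(C)CCC[C@]2(C)C(=O)O)OC(C)=O | target

## Step count and risks

Total: 25 steps. Longest linear sequence: 20 steps (steps 1–13 and 19–25); the side chain takes 5 steps (14–18).

**Risk 1, step 10 (key step).** The boat [3,3] shift may stall, or the ketene acetal may be lost to C-silylation or adventitious hydrolysis during heating. The fallback forms the same C3–C4 bond by a stepwise ionic sequence and uses the same stereochemical relay; it sets out from 12 and returns at 17. Hydroboration of the vinyl group of 12 (9-BBN; NaBO3) should give primary alcohol F1, and I2/PPh3/imidazole the iodide F2. LiN(iPr)2 in THF/HMPA should then close C3–C4 by intramolecular alkylation of the lactone enolate to the bridged 2-oxabicyclo[2.2.2]octan-3-one F3; the two-carbon tether can only reach C4 from the face on which it hangs, so C19 again ends syn to C20. Saponification (KOH, aqueous MeOH) should give 1-hydroxy acid F4. Mitsunobu esterification with 2-(trimethylsilyl)ethanol should give hydroxy ester F5, the neopentyl C1 carbinol not competing with the primary alcohol. PhOC(S)Cl/pyridine/DMAP should give thionocarbonate F6, and Bu3SnH/AIBN (Barton–McCombie deoxygenation) should remove the C1 oxygen to give 17.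

**Risk 2, step 8.** The kinetic ester enolate may attack both diastereotopic enone arms without sufficient discrimination, or may be diverted by ester cleavage or a premature acyclic [3,3] shift. The fallback replaces the kinetic enolate by a reversible, soft malonate Michael addition under thermodynamic control; it sets out from 7 and returns at 11. Acylation of 7 with methyl malonyl chloride (pyridine) should give mixed malonate F7, and the oxidation of step 7 its dienone F8. Cs2CO3 in MeCN should cyclise F8 to the cis-fused α-methoxycarbonyl lactone F9, equilibrating toward the isomer with the vinyl group equatorial. K2CO3/MeI should methylate C4 to give F10, and Krapcho demethoxycarbonylation (LiCl, wet DMSO, 130 °C) should give 11.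

**Risk 3, step 19.** Facial selectivity at C9 may be poor or reversed if the cis-decalin enone reacts through its other ring conformer. The fallback inverts the order in which the two C9 substituents arrive; it sets out from 18 and returns at 27. The same copper-catalysed addition would give the C9 epimer of the silyl enol ether, F11. Saegusa–Ito oxidation (Pd(OAc)2, MeCN) should erase C9 and give the C9-substituted enone F12. Copper hydride conjugate reduction with silyl trapping ([(Ph3P)CuH]6, Me3SiCl) should then deliver hydride to the face the alkyl group had preferred, placing the side chain cis to C20 and regenerating 27.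

## Further compounds

F1 | step 10 | primary alcohol from hydroboration of 12 | OCC[C@H]1OC(=O)C(C)[C@H]2CC(O[Si](C)(C)C(C)(C)C)=CC[C@@]12C
F2 | step 10 | primary iodide from F1 | ICC[C@H]1OC(=O)C(C)[C@H]2CC(O[Si](C)(C)C(C)(C)C)=CC[C@@]12C
F3 | step 10 | bridged 2-oxabicyclo[2.2.2]octan-3-one (C1–O–C19 bridge over ring A) | O=C1O[C@@H]2CC[C@@]1(C)[C@H]3CC(O[Si](C)(C)C(C)(C)C)=CC[C@@]23C
F4 | step 10 | 1-hydroxy C19 acid | O[C@@H]1CC[C@](C)(C(=O)O)[C@H]2CC(O[Si](C)(C)C(C)(C)C)=CC[C@@]12C
F5 | step 10 | 2-(trimethylsilyl)ethyl ester of F4 | O[C@@H]1CC[C@](C)(C(=O)OCC[Si](C)(C)C)[C@H]2CC(O[Si](C)(C)C(C)(C)C)=CC[C@@]12C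
F6 | step 10 | O-phenyl thionocarbonate of F5 | S=C(Oc1ccccc1)O[C@@H]1CC[C@](C)(C(=O)OCC[Si](C)(C)C)[C@H]2CC(O[Si](C)(C)C(C)(C)C)=CC[C@@]12C
F7 | step 8 | methyl (R)-1-(1-methylcyclohexa-2,5-dien-1-yl)allyl malonate | C=C[C@@H](OC(=O)CC(=O)OC)C1(C)C=CCC=C1
F8 | step 8 | methyl (R)-1-(1-methyl-4-oxocyclohexa-2,5-dien-1-yl)allyl malonate | C=C[C@@H](OC(=O)CC(=O)OC)C1(C)C=CC(=O)C=C1
F9 | step 8 | C4-methoxycarbonyl vinyl δ-lactone enone | C=C[C@H]1OC(=O)C(C(=O)OC)[C@H]2CC(=O)C=C[C@@]12C
F10 | step 8 | C4-methyl C4-methoxycarbonyl vinyl δ-lactone enone | C=C[C@H]1OC(=O)C(C)(C(=O)OC)[C@H]2CC(=O)C=C[C@@]12C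
F11 | step 19 | C9 epimer of 27 | C=C[C@@](C)(CC[C@@H]1C=C(O[Si](C)(C)C)C[C@H]2[C@]1(C)CCC[C@]2(C)C(=O)OCC[Si](C)(C)C)O[Si](C)(C)C(C)(C)C
F12 | step 19 | C9-substituted enone (C7=O, C8=C9) | C=C[C@@](C)(CCC1=CC(=O)C[C@H]2[C@]1(C)CCC[C@]2(C)C(=O)OCC[Si](C)(C)C)O[Si](C)(C)C(C)(C)C
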